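**Strategy.** The plan rests on disconnecting the C4′–C4a′ aryl ketone bond of the flavanone (primed locants). Its ring A, once C5′–O and C7′–O carry the same group, is a 2-substituted phloroglucinol ether whose two carbons ortho to the ring oxygen O1′ (C4a′ and C8′) are equivalent. One intramolecular Friedel–Crafts acylation therefore closes the pyranone ring with the flavan necessarily at C6′. The precursor is an (R)-3-aryloxy-3-phenylpropanoic acid whose aryl group is a 3,5-dimethoxyphenyl ring bearing the 2,4-trans-flavan-4-yl unit at C4. Both flanking oxygens are methyl ethers, which keeps the ring symmetric, electron-rich and free of acylable OH. Afterwards only the chelated 5′-OMe is cleaved.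

Key step: step 7

Assumption: the (R,R) antipode of the carbene precursor is taken to deliver the 2S series in step 2; should a trial on the parent flavone show the opposite sense, its mirror image is used and nothing else changes.

Step 1
Reactants: 1 wogonin (5,7-dihydroxy-8-methoxyflavone)
Product: 3 7-(benzyloxy)-5,8-dimethoxyflavone, via 7-O-benzylwogonin 2 (not isolated)
Conditions: BnBr (1.05 equiv), K2CO3, DMF, rt; then MeI (3 equiv), 50 °C
Reagents that add atoms: benzyl bromide, BrCc1ccccc1; iodomethane, CI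
Why: Two Williamson etherifications in sequence on a flavone that already holds the O1/C5/C7/C8 oxygen pattern of the flavan ring A: the free 7-OH is benzylated at room temperature, while the 5-OH, hydrogen-bonded to C4=O, reacts only on warming with the small methyl electrophile.

Step 2
Reactants: 3 7-(benzyloxy)-5,8-dimethoxyflavone
Product: 5 (2S,4S)-7-(benzyloxy)-5,8-dimethoxy-2-phenylchroman-4-ol, via (2S)-flavanone 4 (not isolated)
Conditions: [Ru(cod)(2-methylallyl)2] (5 mol%), (R,R)-SINpEt·HBF4 (1,3-bis[(R)-1-(1-naphthyl)ethyl]imidazolinium tetrafluoroborate, 10 mol%), KOt-Bu (15 mol%), H2 (120 bar), toluene, rt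
Reagents that add atoms: none
Why: Ruthenium–carbene-catalysed asymmetric hydrogenation of a flavone: the chiral ligand fixes the face on which C2=C3 takes up hydrogen, setting C2 as S, and the flavanone 4 is reduced onward to the mainly 2,4-cis flavan-4-ol, whose C4 configuration is irrelevant because C4 is ionised in step 3.

Step 3
Reactants: 5 (2S,4S)-7-(benzyloxy)-5,8-dimethoxy-2-phenylchroman-4-ol; 6 phloroglucinol
Product: 7 2-[(2S,4S)-7-(benzyloxy)-5,8-dimethoxy-2-phenylchroman-4-yl]benzene-1,3,5-triol (2,4-trans)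
Conditions: 6 (5 equiv), TsOH·H2O (10 mol%), 1,4-dioxane, rt
Reagents that add atoms: none
Why: Acid-catalysed Friedel–Crafts alkylation of SN1 type (the flavan-4-ol/phloroglucinol condensation of proanthocyanidin chemistry): the C4 cation, stabilised by O1, 5-OMe and 7-OBn, is captured by threefold-symmetric phloroglucinol (one constitution only) quasi-axially on the face anti to the equatorial C2 phenyl, giving the 2,4-trans (4S) product, which reversibility and relief of strain against the peri 5-OMe also favour.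

Step 4
Reactants: 7 2-[(2S,4S)-7-(benzyloxy)-5,8-dimethoxy-2-phenylchroman-4-yl]benzene-1,3,5-triol; 8 ethyl (S)-3-hydroxy-3-phenylpropanoate
Product: 9 ethyl (3R)-3-{4-[(2S,4S)-7-(benzyloxy)-5,8-dimethoxy-2-phenylchroman-4-yl]-3,5-dihydroxyphenoxy}-3-phenylpropanoate
Conditions: 8 (1.05 equiv), PPh3, DIAD, THF, −20 → 0 °C
Reagents that add atoms: none
Why: Mitsunobu etherification: the alkoxyphosphonium ion of 8 is displaced with inversion (SN2, S → R) by the only unhindered phenol, the one para to the flavanyl group, the other two being screened by that bulky ortho substituent.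

Step 5
Reactants: 9 ethyl (3R)-3-{4-[(2S,4S)-7-(benzyloxy)-5,8-dimethoxy-2-phenylchroman-4-yl]-3,5-dihydroxyphenoxy}-3-phenylpropanoate
Product: 10 ethyl (3R)-3-{4-[(2S,4S)-7-(benzyloxy)-5,8-dimethoxy-2-phenylchroman-4-yl]-3,5-dimethoxyphenoxy}-3-phenylpropanoate
Conditions: Me2SO4 (2.5 equiv), K2CO3, acetone, rt → 40 °C
Reagents that add atoms: dimethyl sulfate, COS(=O)(=O)OC
Why: Williamson O-methylation of both phenols with a hard electrophile in acetone (O- and not C-alkylation), the carbonate being too weak a base to enolise the ester and expel the β-aryloxy group.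

Step 6
Reactants: 10 ethyl (3R)-3-{4-[(2S,4S)-7-(benzyloxy)-5,8-dimethoxy-2-phenylchroman-4-yl]-3,5-dimethoxyphenoxy}-3-phenylpropanoate
Product: 11 (3R)-3-{4-[(2S,4S)-7-(benzyloxy)-5,8-dimethoxy-2-phenylchroman-4-yl]-3,5-dimethoxyphenoxy}-3-phenylpropanoic acid
Conditions: LiOH·H2O (3 equiv), THF/H2O 3:1, 0 °C → rt; then cold 1 M HCl to pH 3–4
Reagents that add atoms: lithium hydroxide, [Li+].[OH-]
Why: Ester saponification (BAc2), which should outrun E1cB loss of the phenol because hydroxide adds to the carbonyl far faster than it enolises the ester and the electron-rich aryloxide is a poor leaving group; C3 is not touched.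

Step 7
Reactants: 11 (3R)-3-{4-[(2S,4S)-7-(benzyloxy)-5,8-dimethoxy-2-phenylchroman-4-yl]-3,5-dimethoxyphenoxy}-3-phenylpropanoic acid
Product: 13 (2R)-6-[(2S,4S)-7-(benzyloxy)-5,8-dimethoxy-2-phenylchroman-4-yl]-5,7-dimethoxy-2-phenylchroman-4-one, via mixed trifluoroacetic anhydride 12 (not isolated)
Conditions: (CF3CO)2O (1.5 equiv), CH2Cl2 (0.02 M), 0 °C, 1–2 h; aq. NaHCO3
Reagents that add atoms: none
Why: The anhydride converts the acid into the acyl trifluoroacetate 12, whose carbonyl carbon (or the acylium ion derived from it) is attacked by the ring carbon ortho to the aryl ether oxygen to give a Wheland intermediate that loses a proton, forming C4′–C4a′. The closest known reaction type is the (CF3CO)2O-mediated intramolecular Friedel–Crafts acylation of 3-aryloxypropanoic acids of phloroglucinol ethers to chroman-4-ones. The pyranone ring (O1′, C2′, C3′, C4′, C4a′, C8a′) closes in a 6-exo-trig mode at the activated carbonyl. No stereocentre is created; C2′ keeps its R configuration because none of its bonds takes part, and the activation is kept cold, dilute and short so that the benzylic aryl ether is not ionised. The one selectivity needed, 6- versus 8-linkage of the flavan, is settled by the substrate: with OMe on both carbons flanking the flavanyl-bearing carbon the two ortho positions are equivalent and attack at either gives the same ketone 13. The methyl caps also keep the ring at trialkoxybenzene reactivity and leave no phenol to be O-acylated, and ring A of the flavan (C6–H) cannot compete because it would have to react intermolecularly.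

Step 8
Reactants: 13 (2R)-6-[(2S,4S)-7-(benzyloxy)-5,8-dimethoxy-2-phenylchroman-4-yl]-5,7-dimethoxy-2-phenylchroman-4-one
Product: 14 (2R)-6-[(2S,4S)-7-(benzyloxy)-5,8-dimethoxy-2-phenylchroman-4-yl]-5-hydroxy-7-methoxy-2-phenylchroman-4-one
Conditions: BCl3 (1.5 equiv, 1 M in CH2Cl2), CH2Cl2, −78 → −20 °C; aq. NaHCO3
Reagents that add atoms: none
Why: Chelation-controlled ether cleavage peri to a carbonyl: BCl3 binds C4′=O, closes a six-membered O–B–O chelate with the 5′-OMe and chloride removes that methyl alone (SN2), the non-chelated 7′-, 5- and 8-OMe groups being inert at this temperature, while any benzyl ether lost here only anticipates step 9.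

Step 9
Reactants: 14 (2R)-6-[(2S,4S)-7-(benzyloxy)-5,8-dimethoxy-2-phenylchroman-4-yl]-5-hydroxy-7-methoxy-2-phenylchroman-4-one
Product: 15 (2R)-5-hydroxy-6-[(2S,4S)-7-hydroxy-5,8-dimethoxy-2-phenylchroman-4-yl]-7-methoxy-2-phenylchroman-4-one (CNP0301559.1)
Conditions: H2 (1 atm), Pd/C (10% palladium on carbon), EtOAc, rt
Reagents that add atoms: none
Why: Catalytic hydrogenolysis of the aryl benzyl ether, which is cleaved far faster than the cyclic benzylic C2–O1 and C2′–O1′ ethers, the chelated ketone staying intact at this pressure and no stereocentre being affected.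

**Compound list**

1 | wogonin (5,7-dihydroxy-8-methoxyflavone) | COc1c(O)cc(O)c2c(=O)cc(-c3ccccc3)oc12 | starting material
2 | 7-(benzyloxy)-5-hydroxy-8-methoxyflavone (7-O-benzylwogonin) | COc1c(OCc3ccccc3)cc(O)c2c(=O)cc(-c3ccccc3)oc12 | intermediate (not isolated)
3 | 7-(benzyloxy)-5,8-dimethoxyflavone | COc1c(OCc3ccccc3)cc(OC)c2c(=O)cc(-c3ccccc3)oc12 | intermediate
4 | (2S)-7-(benzyloxy)-5,8-dimethoxy-2-phenylchroman-4-one | O=C1C[C@@H](c2ccccc2)Oc2c(OC)c(OCc3ccccc3)cc(OC)c21 | intermediate (not isolated)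
5 | (2S,4S)-7-(benzyloxy)-5,8-dimethoxy-2-phenylchroman-4-ol (2,4-cis) | O[C@H]1C[C@@H](c2ccccc2)Oc2c(OC)c(OCc3ccccc3)cc(OC)c21 | intermediate
6 | phloroglucinol (benzene-1,3,5-triol) | Oc1cc(O)cc(O)c1 | starting material
7 | 2-[(2S,4S)-7-(benzyloxy)-5,8-dimethoxy-2-phenylchroman-4-yl]benzene-1,3,5-triol (2,4-trans) | Oc1cc(O)c([C@@H]2C[C@@H](c3ccccc3)Oc3c(OC)c(OCc4ccccc4)cc(OC)c32)c(O)c1 | intermediate
8 | ethyl (S)-3-hydroxy-3-phenylpropanoate | CCOC(=O)C[C@H](O)c1ccccc1 | starting material
9 | ethyl (3R)-3-{4-[(2S,4S)-7-(benzyloxy)-5,8-dimethoxy-2-phenylchroman-4-yl]-3,5-dihydroxyphenoxy}-3-phenylpropanoate | CCOC(=O)C[C@H](c1ccccc1)Oc1cc(O)c([C@@H]2C[C@@H](c3ccccc3)Oc3c(OC)c(OCc4ccccc4)cc(OC)c32)c(O)c1 | intermediate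
10 | ethyl (3R)-3-{4-[(2S,4S)-7-(benzyloxy)-5,8-dimethoxy-2-phenylchroman-4-yl]-3,5-dimethoxyphenoxy}-3-phenylpropanoate | CCOC(=O)C[C@H](c1ccccc1)Oc1cc(OC)c([C@@H]2C[C@@H](c3ccccc3)Oc3c(OC)c(OCc4ccccc4)cc(OC)c32)c(OC)c1 | intermediate
11 | (3R)-3-{4-[(2S,4S)-7-(benzyloxy)-5,8-dimethoxy-2-phenylchroman-4-yl]-3,5-dimethoxyphenoxy}-3-phenylpropanoic acid | OC(=O)C[C@H](c1ccccc1)Oc1cc(OC)c([C@@H]2C[C@@H](c3ccccc3)Oc3c(OC)c(OCc4ccccc4)cc(OC)c32)c(OC)c1 | intermediate (precursor of the key step)
12 | mixed anhydride of 11 with trifluoroacetic acid | O=C(OC(=O)C(F)(F)F)C[C@H](c1ccccc1)Oc1cc(OC)c([C@@H]2C[C@@H](c3ccccc3)Oc3c(OC)c(OCc4ccccc4)cc(OC)c32)c(OC)c1 | intermediate (not isolated)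
13 | (2R)-6-[(2S,4S)-7-(benzyloxy)-5,8-dimethoxy-2-phenylchroman-4-yl]-5,7-dimethoxy-2-phenylchroman-4-one | COc1cc2c(c(OC)c1[C@@H]1C[C@@H](c3ccccc3)Oc3c(OC)c(OCc4ccccc4)cc(OC)c31)C(=O)C[C@H](c1ccccc1)O2 | intermediate (product of the key step)
14 | (2R)-6-[(2S,4S)-7-(benzyloxy)-5,8-dimethoxy-2-phenylchroman-4-yl]-5-hydroxy-7-methoxy-2-phenylchroman-4-one | COc1cc2c(c(O)c1[C@@H]1C[C@@H](c3ccccc3)Oc3c(OC)c(OCc4ccccc4)cc(OC)c31)C(=O)C[C@H](c1ccccc1)O2 | intermediate
15 | (2R)-5-hydroxy-6-[(2S,4S)-7-hydroxy-5,8-dimethoxy-2-phenylchroman-4-yl]-7-methoxy-2-phenylchroman-4-one | COc1cc2c(c(O)c1[C@@H]1C[C@@H](c3ccccc3)Oc3c(OC)c(O)cc(OC)c31)C(=O)C[C@H](c1ccccc1)O2 | target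

**Step count.** Total: 9 steps. Longest linear sequence: 9 steps (1 → 15); phloroglucinol 6 and the hydroxy ester 8 enter as purchased.

**Steps most likely to fail**

Step 4 (Mitsunobu etherification). The etherification may not discriminate well enough between the para phenol and the two flanked phenols. The activated benzylic alcohol may also be lost by elimination to the cinnamate, or may partly ionise with erosion of configuration. The fallback sets out from triol 7 and comes back at 10; it moves the site decision to a bulky silyl chloride and gives the Mitsunobu reaction a single phenol. The para hydroxyl of 7 would be silylated with i-Pr3SiCl (1.0 equiv, imidazole, DMF, 0 °C) to give 2-[(2S,4S)-7-(benzyloxy)-5,8-dimethoxy-2-phenylchroman-4-yl]-5-[(triisopropylsilyl)oxy]benzene-1,3-diol F1. Both remaining phenols would be methylated (Me2SO4, K2CO3, acetone) to the silyl dimethyl ether F2. Bu4NF buffered with AcOH (THF, 0 °C) would then release 4-[(2S,4S)-7-(benzyloxy)-5,8-dimethoxy-2-phenylchroman-4-yl]-3,5-dimethoxyphenol F3. Mitsunobu coupling of F3 with 8 (PPh3, DIAD, toluene, −20 °C) should give 10 directly, with the methylation no longer carried out on a β-aryloxy ester.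

Step 2 (asymmetric hydrogenation). The electron-rich, peri-substituted pyranone may be taken up slowly or with poor facial selectivity. The fallback sets out from flavone 3 and comes back at 5; it replaces enantioselective hydrogenation by a kinetic resolution. Conjugate reduction of 3 with LiBH(s-Bu)3 (THF, −78 °C) would give racemic 7-(benzyloxy)-5,8-dimethoxy-2-phenylchroman-4-one F4. Asymmetric transfer hydrogenation (RuCl[(S,S)-TsDPEN](p-cymene), HCO2H/Et3N, rt, stopped near half conversion) creates the 4S carbinol and should do so quickly only for the 2S enantiomer, which gives the cis alcohol 5. The slow-reacting (2R)-7-(benzyloxy)-5,8-dimethoxy-2-phenylchroman-4-one F5 would be left behind and removed by chromatography.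

Step 7 (key ring closure). The acid set free may ionise the benzylic aryl ether, leading to loss of the C2′ configuration or elimination to a cinnamic acid, and the anhydride may C-trifluoroacetylate ring A of the flavan at C6. The fallback sets out from acid 11 and comes back at 13; it forms the same C4′–C4a′ bond with a nitrogen-based electrophile under base-buffered conditions. Acid 11 would be converted into the N,N-dimethylamide F6 (EDC·HCl, HOBt, Me2NH·HCl, i-Pr2NEt, CH2Cl2, 0 °C). Activation with Tf2O and 2-chloropyridine (CH2Cl2, −78 → 0 °C) should close the ring in a Vilsmeier–Haack-type acylation to the cyclic iminium triflate F7, by symmetry again at either ortho carbon. Aqueous NaHCO3 would hydrolyse F7 to ketone 13.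

**Further compounds**

F1 | step 4 | 2-[(2S,4S)-7-(benzyloxy)-5,8-dimethoxy-2-phenylchroman-4-yl]-5-[(triisopropylsilyl)oxy]benzene-1,3-diol | CC(C)[Si](Oc1cc(O)c([C@@H]2C[C@@H](c3ccccc3)Oc3c(OC)c(OCc4ccccc4)cc(OC)c32)c(O)c1)(C(C)C)C(C)C
F2 | step 4 | {4-[(2S,4S)-7-(benzyloxy)-5,8-dimethoxy-2-phenylchroman-4-yl]-3,5-dimethoxyphenoxy}triisopropylsilane | CC(C)[Si](Oc1cc(OC)c([C@@H]2C[C@@H](c3ccccc3)Oc3c(OC)c(OCc4ccccc4)cc(OC)c32)c(OC)c1)(C(C)C)C(C)C
F3 | step 4 | 4-[(2S,4S)-7-(benzyloxy)-5,8-dimethoxy-2-phenylchroman-4-yl]-3,5-dimethoxyphenol | Oc1cc(OC)c([C@@H]2C[C@@H](c3ccccc3)Oc3c(OC)c(OCc4ccccc4)cc(OC)c32)c(OC)c1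
F4 | step 2 | rac-7-(benzyloxy)-5,8-dimethoxy-2-phenylchroman-4-one | O=C1CC(c2ccccc2)Oc2c(OC)c(OCc3ccccc3)cc(OC)c21
F5 | step 2 | (2R)-7-(benzyloxy)-5,8-dimethoxy-2-phenylchroman-4-one | O=C1C[C@H](c2ccccc2)Oc2c(OC)c(OCc3ccccc3)cc(OC)c21
F6 | step 7 | (3R)-3-{4-[(2S,4S)-7-(benzyloxy)-5,8-dimethoxy-2-phenylchroman-4-yl]-3,5-dimethoxyphenoxy}-N,N-dimethyl-3-phenylpropanamide | CN(C)C(=O)C[C@H](c1ccccc1)Oc1cc(OC)c([C@@H]2C[C@@H](c3ccccc3)Oc3c(OC)c(OCc4ccccc4)cc(OC)c32)c(OC)c1
F7 | step 7 | N-{(2R)-6-[(2S,4S)-7-(benzyloxy)-5,8-dimethoxy-2-phenylchroman-4-yl]-5,7-dimethoxy-2-phenylchroman-4-ylidene}-N-methylmethanaminium trifluoromethanesulfonate | C[N+](C)=C1C[C@H](c2ccccc2)Oc2cc(OC)c([C@@H]3C[C@@H](c4ccccc4)Oc4c(OC)c(OCc5ccccc5)cc(OC)c43)c(OC)c21.[O-]S(=O)(=O)C(F)(F)F
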